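## Retrosynthetic overview
1. The cyclopentane is closed last. A redox-neutral Pd(II) alkenylative cyclisation of an allenyl aldehyde with a dienylboronate makes C1–C2 and C15–C16, sets C1 and C2, and delivers the whole side chain.
2. The enal and the 3-hydroxypropyl chain are one masked unit, a tetrahydropyranyl ketal. It is unmasked by Mukaiyama addition of a propanal enol silane followed by β-elimination.
3. Key step: a donor–acceptor cyclopropane and a tethered methyl ketone undergo an intramolecular [3+2] cross-cycloaddition. The cyclohexane and a bridging oxolane form together, and C5 and C6 are set from C10.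
4. The cyclopropane comes from dihydropyran, methyl vinyl ketone and ethyl diazoacetate, followed by C-alkylation with 5-iodopenta-1,2-diene.
5. Ring order: pyran (purchased) → cyclopropane → cyclohexane plus oxa-bridge in one operation → pyran and bridge opened → cyclopentane.

Locants: C1–C10 follow the spiro[4.5]decane numbering of the target.
- C1 = CHOH
- C2 = CH bearing the trienyl chain
- C5 = spiro carbon
- C6 = C(CH3)OH
- C9 = alkylidene carbon
- C10 = CH bearing the hydroxypropyl chain

The route is written for the hand of the t-Bu-box ligand that gives the drawn cyclopropane enantiomer. Both hands are equally available.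

## Route

Step 1
Reactants: 1 3,4-dihydro-2H-pyran; 2 methyl vinyl ketone
Product: 5 4-(3,4-dihydro-2H-pyran-6-yl)butan-2-one, via 6-lithio-3,4-dihydro-2H-pyran 3 (not isolated), via lithium bis(3,4-dihydro-2H-pyran-6-yl)cuprate 4 (not isolated)
Conditions: 1 (2 equiv), t-BuLi (2 equiv), THF/pentane, −78 to 0 °C; CuI (1 equiv), −40 °C; 2 (1 equiv), −78 °C; aq NH4Cl/NH3 quench; basic alumina
Reagents that add atoms: none
Why: α-Lithiation of the cyclic enol ether and Gilman-cuprate conjugate addition of the α-alkoxyvinyl group to the enone joins nine target carbons (hydroxypropyl chain, C10, C9, C8, C7, C6 and its methyl) without creating a stereocentre.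

Step 2
Reactants: 5 4-(3,4-dihydro-2H-pyran-6-yl)butan-2-one; 6 ethyl diazoacetate
Product: 7 ethyl (1S,6S)-1-(3-oxobutyl)-2-oxabicyclo[4.1.0]heptane-7-carboxylate (C7 epimers)
Conditions: CuOTf·½C6H6 (1 mol %), t-Bu-box (1.2 mol %, enantiomer selected for (1S,6S)-7), CH2Cl2, rt, 6 added over 10 h
Reagents that add atoms: none
Why: Cu(I)–bis(oxazoline) asymmetric carbene transfer picks the electron-rich enol ether over the ketone, the suprafacial addition enforces the cis ring fusion, the catalyst-selected alkene face fixes the future C10 together with the ketal carbon, and the C7 epimers converge later.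

Step 3
Reactants: 8 but-3-yn-1-ol
Product: 9 penta-3,4-dien-1-ol
Conditions: (CH2O)n, CuBr (0.3 equiv), i-Pr2NH, 1,4-dioxane, reflux
Reagents that add atoms: paraformaldehyde (formaldehyde) C=O
Why: Crabbé homologation (Mannich base formation followed by a retro-imino-ene hydride shift) converts the terminal alkyne into the terminal allene and adds the future exocyclic methylene carbon.

Step 4
Reactants: 9 penta-3,4-dien-1-ol
Product: 10 5-iodopenta-1,2-diene
Conditions: I2, PPh3, imidazole, CH2Cl2, 0 °C
Reagents that add atoms: iodine II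
Why: The Appel iodination replaces the primary hydroxyl by SN2 displacement of the oxyphosphonium ion under neutral conditions that leave the allene intact.

Step 5
Reactants: 7 ethyl (1S,6S)-1-(3-oxobutyl)-2-oxabicyclo[4.1.0]heptane-7-carboxylate; 10 5-iodopenta-1,2-diene
Product: 12 ethyl (1S,6S)-1-(3-oxobutyl)-7-(penta-3,4-dien-1-yl)-2-oxabicyclo[4.1.0]heptane-7-carboxylate (C7 epimers), via dilithium bis-enolate 11 (not isolated)
Conditions: LDA (2.2 equiv), THF, −78 °C; 10 (1.05 equiv), DMPU, −78 to −45 °C; AcOH/THF quench at −78 °C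
Reagents that add atoms: none
Why: This is the alkylation of a 2-alkoxycyclopropanecarboxylate enolate, in which the methyl ketone is parked as its kinetic lithium enolate that is far less reactive toward an unactivated primary iodide at this temperature and is reprotonated on quench, and the configuration of the new quaternary carbon does not matter because the next step planarises it.

Step 6
Reactants: 12 ethyl (1S,6S)-1-(3-oxobutyl)-7-(penta-3,4-dien-1-yl)-2-oxabicyclo[4.1.0]heptane-7-carboxylate
Product: 13 ethyl 6-methyl-5-(penta-3,4-dien-1-yl)octahydro-6,8a-epoxychromene-5-carboxylate (CO2Et exo = syn to the O-bridge; pyran CH2-4 exo; pentadienyl endo)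
Conditions: Sc(OTf)3 (10 mol %), 4 Å MS, CH2Cl2, −20 °C to rt
Reagents that add atoms: none
Why: Proposed new method: Sc(III) binds the ester and heterolyses the push–pull C1–C7 bond to a pyranyl oxocarbenium/scandium ester-enolate zwitterion, the enolate carbon adds to the tethered methyl ketone through a Sc-chelated closed six-ring aldol transition state that keeps CO2Et syn to the new C–O bond, and the alkoxide collapses on the oxocarbenium ion, so the cyclohexane and the bridging oxolane form together and C5 and C6 are set from the untouched C10 centre because the bridge can close only on the face that carries the enolate arm, the closest known reaction type being the Lewis-acid-catalysed intramolecular [3+2] cross-cycloaddition of donor–acceptor cyclopropanes with tethered carbonyl groups.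

Step 7
Reactants: 14 propanal
Product: 15 trimethyl(prop-1-en-1-yloxy)silane (E/Z mixture)
Conditions: TMSCl, Et3N, DMF, 80 °C
Reagents that add atoms: chlorotrimethylsilane C[Si](C)(C)Cl
Why: House silyl enol ether formation under equilibrating amine conditions gives the aldehyde enol silane, whose geometry is irrelevant because the derived stereocentre is erased later.

Step 8
Reactants: 13 ethyl 6-methyl-5-(penta-3,4-dien-1-yl)octahydro-6,8a-epoxychromene-5-carboxylate; 15 trimethyl(prop-1-en-1-yloxy)silane
Product: 16 ethyl 6-methyl-8a-(1-oxopropan-2-yl)-5-(penta-3,4-dien-1-yl)-6-(trimethylsilyloxy)octahydro-2H-chromene-5-carboxylate (epimers at C8a and the side-chain CH)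
Conditions: TMSOTf (10 mol %), CH2Cl2, −78 °C
Reagents that add atoms: none
Why: In this Noyori-type TMSOTf-catalysed Mukaiyama aldol addition to a ketal only the strained oxa-bridge can ionise (loss of the pyran oxygen would require a bridgehead oxocarbenium ion), the enol silane attacks the pyranyl oxocarbenium carbon C9, silyl transfer caps the C6 oxygen as its TMS ether, and the two new stereocentres are destroyed in step 10.

Step 9
Reactants: 16 ethyl 6-methyl-8a-(1-oxopropan-2-yl)-5-(penta-3,4-dien-1-yl)-6-(trimethylsilyloxy)octahydro-2H-chromene-5-carboxylate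
Product: 17 2-[5-(hydroxymethyl)-6-methyl-5-(penta-3,4-dien-1-yl)-6-(trimethylsilyloxy)octahydro-2H-chromen-8a-yl]propan-1-ol
Conditions: LiAlH4, THF, 0 °C to rt; Na2SO4·10H2O work-up
Reagents that add atoms: none
Why: Hydride reduction takes the hindered ester and the aldehyde to primary alcohols while the third primary oxygen stays locked in the pyran ring, so no protecting group is needed, and the allene, the pyranyl ether and the tertiary silyl ether are inert.

Step 10
Reactants: 17 2-[5-(hydroxymethyl)-6-methyl-5-(penta-3,4-dien-1-yl)-6-(trimethylsilyloxy)octahydro-2H-chromen-8a-yl]propan-1-ol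
Product: 19 (1R,2S,6R,5Z)-2-hydroxy-6-(3-hydroxypropyl)-2-methyl-5-(1-oxopropan-2-ylidene)-1-(penta-3,4-dien-1-yl)cyclohexane-1-carbaldehyde, via pyranyl dialdehyde 18 (not isolated)
Conditions: DMP (2.5 equiv), CH2Cl2, 0 °C to rt; then acetone/H2O, p-TsOH·H2O (10 mol %), rt
Reagents that add atoms: none
Why: Dess–Martin oxidation of both primary alcohols is followed by acid-catalysed β-elimination of the tertiary pyranyl oxygen (a retro-oxa-Michael reaction, the last stage of an Isler-type enol ether condensation), which frees the 3-hydroxypropyl chain, forms the tetrasubstituted enal and removes the TMS group, the reversible oxa-Michael addition equilibrates the alkene toward the Z isomer that puts the flat CHO next to the branched C10, and any E isomer is separated and resubmitted.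

Step 11
Reactants: 20 5-bromo-2-methylpent-2-ene; 21 prop-2-yn-1-ol
Product: 24 (Z)-3-iodo-2-(4-methylpent-3-en-1-yl)prop-2-en-1-ol, via 4-methylpent-3-enylmagnesium bromide 22 (not isolated), via chelated alkenylmagnesium alkoxide 23 (not isolated)
Conditions: 20 (2.2 equiv), Mg, THF; 21 (1 equiv), CuI (10 mol %), THF, −10 °C to rt; I2, −40 to 0 °C
Reagents that add atoms: iodine II
Why: Copper-catalysed anti-carbomagnesiation of propargyl alcohol places the alkyl group on C2 and magnesium on C3 within a five-membered magnesium alkoxide chelate, and iodinolysis with retention leaves iodine cis to CH2OH, which is the geometry of the trisubstituted side-chain alkene.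

Step 12
Reactants: 24 (Z)-3-iodo-2-(4-methylpent-3-en-1-yl)prop-2-en-1-ol; 25 4,4,5,5-tetramethyl-2-vinyl-1,3,2-dioxaborolane
Product: 26 (2Z,4E)-2-(4-methylpent-3-en-1-yl)-5-(4,4,5,5-tetramethyl-1,3,2-dioxaborolan-2-yl)penta-2,4-dien-1-ol
Conditions: Pd(OAc)2 (5 mol %), P(o-tol)3 (10 mol %), AgOAc (1.1 equiv), MeCN, 50 °C
Reagents that add atoms: none
Why: The boron-retentive Heck–Mizoroki coupling of a vinylboronate proceeds by syn-insertion and syn-β-hydride elimination to give the new E alkene with retention of the vinyl iodide geometry, and the base-free silver conditions suppress the competing Suzuki pathway.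

Step 13
Reactants: 26 (2Z,4E)-2-(4-methylpent-3-en-1-yl)-5-(4,4,5,5-tetramethyl-1,3,2-dioxaborolan-2-yl)penta-2,4-dien-1-ol
Product: 27 (2Z,4E)-2-(4-methylpent-3-en-1-yl)-5-(4,4,5,5-tetramethyl-1,3,2-dioxaborolan-2-yl)penta-2,4-dien-1-yl acetate
Conditions: Ac2O, pyridine, DMAP (cat.), CH2Cl2, 0 °C
Reagents that add atoms: acetic anhydride CC(=O)OC(C)=O
Why: DMAP-catalysed acylation puts the only acetate of the target on the fragment before the coupling, so no hydroxyl group has to be differentiated at the end, and the pinacol boronate is inert.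

Step 14
Reactants: 19 (1R,2S,6R,5Z)-2-hydroxy-6-(3-hydroxypropyl)-2-methyl-5-(1-oxopropan-2-ylidene)-1-(penta-3,4-dien-1-yl)cyclohexane-1-carbaldehyde; 27 (2Z,4E)-2-(4-methylpent-3-en-1-yl)-5-(4,4,5,5-tetramethyl-1,3,2-dioxaborolan-2-yl)penta-2,4-dien-1-yl acetate
Product: 28 CNP0205332.1 (target; 1R,2S,5S,6S,10R; 9Z enal)
Conditions: [Pd(dppp)(H2O)2](OTf)2 (5 mol %), 1,4-dioxane/H2O 10:1, 40 °C
Reagents that add atoms: none
Why: In this Pd-catalysed alkenylative cyclisation of an allenyl aldehyde with an organoboron reagent, transmetalation gives a dienyl–Pd(II) species that adds to the central allene carbon, the resulting allyl–Pd attacks the neopentyl aldehyde through a compact bicyclic transition state that gives the cis-2-(1-alkenylvinyl)cyclopentanol, the metal-bound carbonyl oxygen turns away from the C6 carbon bearing CH3 and OH toward the C10–H side (non-chelate 1,3-anti) and thereby sets C1 (R) and C2 (S), the hindered conjugated enal is not attacked, and the allylic acetate survives because no Pd(0) is involved.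

## Compound list
1 | 3,4-dihydro-2H-pyran | C1=COCCC1 | starting material
2 | methyl vinyl ketone | C=CC(C)=O | starting material
3 | 6-lithio-3,4-dihydro-2H-pyran | [Li]C1=CCCCO1 | intermediate
4 | lithium bis(3,4-dihydro-2H-pyran-6-yl)cuprate | [Li+].C1(=CCCCO1)[Cu-]C1=CCCCO1 | intermediate
5 | 4-(3,4-dihydro-2H-pyran-6-yl)butan-2-one | CC(=O)CCC1=CCCCO1 | intermediate
6 | ethyl diazoacetate | CCOC(=O)C=[N+]=[N-] | starting material
7 | ethyl (1S,6S)-1-(3-oxobutyl)-2-oxabicyclo[4.1.0]heptane-7-carboxylate (C7 epimers) | CCOC(=O)C1[C@@H]2CCCO[C@@]21CCC(C)=O | intermediate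
8 | but-3-yn-1-ol | C#CCCO | starting material
9 | penta-3,4-dien-1-ol | C=C=CCCO | intermediate
10 | 5-iodopenta-1,2-diene | C=C=CCCI | intermediate
11 | dilithium bis-enolate of 7 | CCOC(O[Li])=C1[C@@H]2CCCO[C@@]21CCC(=C)O[Li] | intermediate
12 | ethyl (1S,6S)-1-(3-oxobutyl)-7-(penta-3,4-dien-1-yl)-2-oxabicyclo[4.1.0]heptane-7-carboxylate (C7 epimers) | CCOC(=O)C1(CCC=C=C)[C@@H]2CCCO[C@@]21CCC(C)=O | intermediate
13 | ethyl 6-methyl-5-(penta-3,4-dien-1-yl)octahydro-6,8a-epoxychromene-5-carboxylate (ester exo, pyran CH2 exo) | CCOC(=O)[C@]1(CCC=C=C)[C@@H]2CCCO[C@@]23CC[C@]1(C)O3 | intermediate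
14 | propanal | CCC=O | starting material
15 | trimethyl(prop-1-en-1-yloxy)silane (E/Z) | CC=CO[Si](C)(C)C | intermediate
16 | ethyl 6-methyl-8a-(1-oxopropan-2-yl)-5-(penta-3,4-dien-1-yl)-6-(trimethylsilyloxy)octahydro-2H-chromene-5-carboxylate (epimers at C8a and side-chain CH) | CCOC(=O)[C@]1(CCC=C=C)[C@@H]2CCCOC2(C(C)C=O)CC[C@]1(C)O[Si](C)(C)C | intermediate
17 | 2-[5-(hydroxymethyl)-6-methyl-5-(penta-3,4-dien-1-yl)-6-(trimethylsilyloxy)octahydro-2H-chromen-8a-yl]propan-1-ol | OC[C@]1(CCC=C=C)[C@@H]2CCCOC2(C(C)CO)CC[C@]1(C)O[Si](C)(C)C | intermediate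
18 | pyranyl dialdehyde (bis-oxidised 17) | O=C[C@]1(CCC=C=C)[C@@H]2CCCOC2(C(C)C=O)CC[C@]1(C)O[Si](C)(C)C | intermediate
19 | (1R,2S,6R,5Z)-2-hydroxy-6-(3-hydroxypropyl)-2-methyl-5-(1-oxopropan-2-ylidene)-1-(penta-3,4-dien-1-yl)cyclohexane-1-carbaldehyde | O=C[C@]1(CCC=C=C)[C@H](CCCO)/C(=C(/C)C=O)CC[C@]1(C)O | intermediate
20 | 5-bromo-2-methylpent-2-ene | CC(C)=CCCBr | starting material
21 | prop-2-yn-1-ol | C#CCO | starting material
22 | 4-methylpent-3-enylmagnesium bromide | CC(C)=CCC[Mg]Br | intermediate
23 | chelated alkenylmagnesium alkoxide | Br[Mg]/C=C(/CCC=C(C)C)CO[Mg]Br | intermediate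
24 | (Z)-3-iodo-2-(4-methylpent-3-en-1-yl)prop-2-en-1-ol | I/C=C(/CCC=C(C)C)CO | intermediate
25 | 4,4,5,5-tetramethyl-2-vinyl-1,3,2-dioxaborolane | C=CB1OC(C)(C)C(C)(C)O1 | starting material
26 | (2Z,4E)-2-(4-methylpent-3-en-1-yl)-5-(pinacolboryl)penta-2,4-dien-1-ol | CC1(C)OB(/C=C/C=C(/CCC=C(C)C)CO)OC1(C)C | intermediate
27 | (2Z,4E)-2-(4-methylpent-3-en-1-yl)-5-(pinacolboryl)penta-2,4-dien-1-yl acetate | CC1(C)OB(/C=C/C=C(/CCC=C(C)C)COC(C)=O)OC1(C)C | intermediate
28 | CNP0205332.1 | C=C(/C=C/C=C(/CCC=C(C)C)COC(C)=O)[C@@H]1CC[C@]2([C@H](CCCO)/C(=C(/C)C=O)CC[C@]2(C)O)[C@@H]1O | target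

## Step count and risks
Total step count: 14.
Longest linear sequence: 8 steps. It runs through steps 1, 2, 5, 6, 8, 9, 10, 14 from dihydropyran. The path from but-3-yn-1-ol (steps 3, 4, 5, 6, 8, 9, 10, 14) has the same length.

**Step 6.** The cross-cycloaddition has three ways to go wrong:
- it may stop at the zwitterion;
- the oxocarbenium ion may lose a proton;
- the spiro carbon may form with the ester endo.

The fallback sets out from 12 and comes back at 13. It replaces the Lewis-acid cycloaddition with a reductive, chelation-controlled ring closure. NBS in MeOH opens the donor–acceptor cyclopropane by 1,3-bromomethoxylation to the tertiary α-bromo ester methyl ketal F1. SmI2 in THF at −78 °C converts F1 into a samarium(III) enolate. This enolate adds to the methyl ketone in an intramolecular Reformatsky reaction through a Sm-bridged chair and gives the cis-β-hydroxy ester methyl ketal F2. PPTS in CH2Cl2 then closes the oxa-bridge with loss of methanol and gives 13.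

**Step 8** (together with the alkene geometry of step 10). The enol silane may fail to reach the hindered C9 oxocarbenium carbon.

The fallback sets out from 13 and comes back at 19. It uses nucleophilic addition to the free ketone instead.
- Dilute HCl in THF hydrolyses the ketal to the keto diol ester F3.
- TBSCl and imidazole give the primary silyl ether F4.
- Excess (1-ethoxyprop-1-en-2-yl)lithium, made from 2-bromo-1-ethoxyprop-1-ene and t-BuLi, adds to the ketone and gives the tertiary allylic alcohol F5.
- 1 M HCl work-up transposes F5 to the enal ester F6.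
- DIBAL-H reduces the ester and the enal to the triol F7.
- DMP gives the silylated dialdehyde F8.
- HF·pyridine removes the silyl group and gives 19.

**Step 14.** Several things can go wrong in the three-component cyclisation:
- transmetalation of the pinacol boronate may be slow;
- the boronate may add directly to an aldehyde;
- adventitious Pd(0) may ionise the allylic acetate;
- the aldehyde face selectivity may be poor.

The fallback sets out from 19 and 27 and comes back at 28. It separates ring closure from chain attachment. Copper-catalysed borylative cyclisation of 19 (IMesCuCl cat., NaOt-Bu cat., B2pin2, MeOH, THF) adds boron to the central allene carbon. The 2-boryl allylcopper closes onto the aldehyde and gives the vinylboronate spiro diol F9. NIS in MeCN converts 27 with retention into the dienyl iodide acetate F10. A fast room-temperature Suzuki coupling of F9 and F10 (Pd(dppf)Cl2, K3PO4, THF/H2O) gives 28.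

## Further compounds
F1 | step 6 | ethyl 2-bromo-2-[(3R)-2-methoxy-2-(3-oxobutyl)tetrahydropyran-3-yl]hepta-5,6-dienoate | CCOC(=O)C(Br)(CCC=C=C)[C@@H]1CCCOC1(OC)CCC(C)=O
F2 | step 6 | ethyl 6-hydroxy-8a-methoxy-6-methyl-5-(penta-3,4-dien-1-yl)octahydro-2H-chromene-5-carboxylate | CCOC(=O)[C@]1(CCC=C=C)[C@@H]2CCCOC2(OC)CC[C@]1(C)O
F3 | step 8 | ethyl 2-hydroxy-6-(3-hydroxypropyl)-2-methyl-5-oxo-1-(penta-3,4-dien-1-yl)cyclohexane-1-carboxylate | CCOC(=O)[C@]1(CCC=C=C)[C@H](CCCO)C(=O)CC[C@]1(C)O
F4 | step 8 | primary TBS ether of F3 | CCOC(=O)[C@]1(CCC=C=C)[C@H](CCCO[Si](C)(C)C(C)(C)C)C(=O)CC[C@]1(C)O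
F5 | step 8 | 5-(1-ethoxyprop-1-en-2-yl)-5-hydroxy adduct of F4 | CCOC(=O)[C@]1(CCC=C=C)[C@H](CCCO[Si](C)(C)C(C)(C)C)C(O)(C(C)=COCC)CC[C@]1(C)O
F6 | step 8 | (5Z)-5-(1-oxopropan-2-ylidene) ester TBS ether | CCOC(=O)[C@]1(CCC=C=C)[C@H](CCCO[Si](C)(C)C(C)(C)C)/C(=C(/C)C=O)CC[C@]1(C)O
F7 | step 8 | triol TBS ether from reduction of F6 | OC[C@]1(CCC=C=C)[C@H](CCCO[Si](C)(C)C(C)(C)C)/C(=C(/C)CO)CC[C@]1(C)O
F8 | step 8 | primary TBS ether of 19 | O=C[C@]1(CCC=C=C)[C@H](CCCO[Si](C)(C)C(C)(C)C)/C(=C(/C)C=O)CC[C@]1(C)O
F9 | step 14 | spiro diol carrying a 1-(pinacolboryl)vinyl group at C2 | C=C(B1OC(C)(C)C(C)(C)O1)[C@@H]1CC[C@]2([C@H](CCCO)/C(=C(/C)C=O)CC[C@]2(C)O)[C@@H]1O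
F10 | step 14 | (2Z,4E)-5-iodo-2-(4-methylpent-3-en-1-yl)penta-2,4-dien-1-yl acetate | I/C=C/C=C(/CCC=C(C)C)COC(C)=O
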